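The route rests on cutting the central benzene ring. It is a resorcinol in which C3a′ of the second dihydrobenzofuran lies between the two oxygen-bearing carbons (C4′, C7a′), and C6′, para to C3a′, carries the first dihydrobenzofuran. A cyclobutenone–siloxyalkyne benzannulation delivers exactly this 2,5-disubstituted resorcinol. Heating cyclobutenone 18 (the whole stilbene–dihydrobenzofuran half on the enone β-carbon) with siloxyalkyne 34 (both remaining aryl groups on a stereodefined two-carbon chain) joins the halves through two C–C bonds and closes the aromatic ring by a third, giving mono-silyl resorcinol 39. All other phenols are benzyl-protected, so only desilylation, cationic closure of the second dihydrobenzofuran and cold debenzylation remain.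

Key step: step 20

Remarks on the chemistry (assumptions and design choices):
- Phenols are carried as benzyl-type ethers, not methyl ethers: a final Lewis-acid O-demethylation would endanger the electron-rich stilbene and both 2-aryl-dihydrobenzofurans, whereas BCl3/C6HMe5 removes benzyl groups at −78 °C.
- The styryl group is attached only after the four-membered ring exists (step 11), because dichloroketene also adds to electron-rich stilbenes.
- The carbinol carbon of 34 is carried as 4S, the configuration a syn-selective aldol delivers (C3 is R); it is ionised in step 21 and does not reach the target.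
- Rh2(S-PTTL)4, dirhodium tetrakis[N-phthaloyl-(S)-tert-leucinate], is assumed to give the 2R insertion product, as with related benzyl aryl ethers; if the sense is opposite, the (R)-catalyst is used.
- Step 2 consumes two equivalents of chloride 3, one for each phenol of 2.

Step 1
Reactants: 1 4-bromo-2,6-dimethoxybenzaldehyde
Product: 2 4-bromo-2,6-dihydroxybenzaldehyde
Conditions: BBr3, CH2Cl2, −78 → 25 °C; H2O
Reagents that add atoms: none
Why: Lewis-acid cleavage of aryl methyl ethers (BBr3 demethylation) is routine on this simple, acid-stable benzaldehyde, and doing it first keeps every later, sensitive intermediate free of methyl ethers.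

Step 2
Reactants: 2 4-bromo-2,6-dihydroxybenzaldehyde; 3 4-(benzyloxy)benzyl chloride
Product: 4 4-bromo-2,6-bis{[4-(benzyloxy)benzyl]oxy}benzaldehyde
Conditions: 3 (2.2 equiv), K2CO3, n-Bu4NI (cat.), DMF, 60 °C
Reagents that add atoms: 4-(benzyloxy)benzyl chloride (the second equivalent of 3), ClCc1ccc(OCc2ccccc2)cc1
Why: A twofold Williamson etherification with two equivalents of 3 installs two identical ethers, one of which later supplies C2 with its aryl group while the other protects the C4 phenol, so the two phenols need not be told apart.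

Step 3
Reactants: 4 bis-ether aldehyde
Product: 5 5-bromo-1,3-bis{[4-(benzyloxy)benzyl]oxy}-2-(2-methoxyvinyl)benzene (E/Z mixture)
Conditions: [Ph3PCH2OMe]Cl, KOt-Bu, THF, 0 → 25 °C
Reagents that add atoms: (methoxymethyl)triphenylphosphonium chloride, COC[P+](c1ccccc1)(c1ccccc1)c1ccccc1.[Cl-]
Why: Wittig methoxymethylenation adds the one carbon needed for the arylacetate and tolerates the hindered 2,6-dialkoxybenzaldehyde, the alkene geometry being irrelevant.

Step 4
Reactants: 5 enol ether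
Product: 6 methyl 2-(4-bromo-2,6-bis{[4-(benzyloxy)benzyl]oxy}phenyl)acetate
Conditions: [C5H5NH][CrO3Cl] (pyridinium chlorochromate), CH2Cl2, 25 °C
Reagents that add atoms: pyridinium chlorochromate, [O-][Cr](=O)(=O)Cl.c1cc[nH+]cc1
Why: Chlorochromate oxidation of an aldehyde-derived enol ether gives the ester directly (addition of chlorochromate to the protonated enol ether, then collapse of the chromate ester), completing the homologation in two steps.

Step 5
Reactants: 6 methyl arylacetate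
Product: 7 methyl 2-(4-bromo-2,6-bis{[4-(benzyloxy)benzyl]oxy}phenyl)-2-diazoacetate
Conditions: 4-AcNHC6H4SO2N3, DBU, MeCN, 0 → 25 °C
Reagents that add atoms: 4-acetamidobenzenesulfonyl azide, CC(=O)Nc1ccc(cc1)S(=O)(=O)N=[N+]=[N-]
Why: Regitz diazo transfer to the arylacetate enolate is the standard entry to aryldiazoacetates.

Step 6
Reactants: 7 aryldiazoacetate
Product: 9 methyl (2R,3R)-4-{[4-(benzyloxy)benzyl]oxy}-2-[4-(benzyloxy)phenyl]-6-bromo-2,3-dihydrobenzofuran-3-carboxylate, via cis ester 8 (not isolated)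
Conditions: Rh2(S-PTTL)4 (1 mol %), PhMe, −60 °C; then NaOMe, MeOH–THF, 25 °C
Reagents that add atoms: none
Why: Enantioselective intramolecular 1,5 C–H insertion of the rhodium carbene into an ether CH2 (activated by oxygen and the 4-alkoxyphenyl group, either of the two identical ethers giving the same product) closes the dihydrobenzofuran with the chiral carboxylate ligands setting C2 as R, and base epimerisation of the ester α-carbon then gives the thermodynamically preferred 2,3-trans isomer (3R).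

Step 7
Reactants: 9 trans ester
Product: 11 (2R,3R)-4-{[4-(benzyloxy)benzyl]oxy}-2-[4-(benzyloxy)phenyl]-6-bromo-3-ethynyl-2,3-dihydrobenzofuran, via aldehyde 10 (not isolated)
Conditions: i-Bu2AlH, CH2Cl2, −78 °C; then MeOH, MeC(O)C(N2)P(O)(OMe)2, K2CO3, −78 → 25 °C
Reagents that add atoms: dimethyl (1-diazo-2-oxopropyl)phosphonate, COP(=O)(OC)C(=[N+]=[N-])C(C)=O
Why: Partial reduction of the ester and in-situ Seyferth–Gilbert homologation with the Ohira–Bestmann reagent give the terminal alkyne in one pot, and although C3 of aldehyde 10 can epimerise under base, the 2,3-trans arrangement dictated by the stable C2 centre is the favoured one, so C3 stays R.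

Step 8
Reactants: 11 ethynyl dihydrobenzofuran; 12 trichloroacetyl chloride
Product: 14 3-{(2R,3S)-4-{[4-(benzyloxy)benzyl]oxy}-2-[4-(benzyloxy)phenyl]-6-bromo-2,3-dihydrobenzofuran-3-yl}-4,4-dichlorocyclobut-2-en-1-one, via dichloroketene 13 (not isolated)
Conditions: Zn(Cu), Et2O–DME, 25 °C
Reagents that add atoms: none
Why: The (2+2) cycloaddition of dichloroketene (made in situ by zinc dechlorination of the acid chloride) to a terminal alkyne gives the 3-substituted 4,4-dichlorocyclobutenone regioselectively, and at this stage the substrate holds no alkene that could compete (the C3 descriptor becomes S only through CIP priorities, the trans geometry is unchanged).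

Step 9
Reactants: 14 dichlorocyclobutenone
Product: 15 3-{(2R,3R)-4-{[4-(benzyloxy)benzyl]oxy}-2-[4-(benzyloxy)phenyl]-6-bromo-2,3-dihydrobenzofuran-3-yl}cyclobut-2-en-1-one
Conditions: Zn, AcOH, TMEDA, EtOH, 0 → 25 °C
Reagents that add atoms: none
Why: Buffered zinc reduction of the α,α-dichloroketone is the standard second half of this cyclobutenone synthesis and leaves the aryl bromide and the benzyl ethers untouched.

Step 10
Reactants: 16 1-(benzyloxy)-4-ethynylbenzene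
Product: 17 (E)-2-{2-[4-(benzyloxy)phenyl]vinyl}-4,4,5,5-tetramethyl-1,3,2-dioxaborolane
Conditions: HBpin, Cp2Zr(H)Cl (5 mol %), Et3N (cat.), CH2Cl2, 25 °C
Reagents that add atoms: pinacolborane, [H]B1OC(C)(C)C(C)(C)O1
Why: Zirconocene-catalysed hydroboration of a terminal alkyne with pinacolborane is a syn, anti-Markovnikov addition and therefore gives the (E)-vinylboronate.

Step 11
Reactants: 15 bromo cyclobutenone; 17 (E)-vinylboronate
Product: 18 3-{(2R,3R)-4-{[4-(benzyloxy)benzyl]oxy}-2-[4-(benzyloxy)phenyl]-6-[(E)-4-(benzyloxy)styryl]-2,3-dihydrobenzofuran-3-yl}cyclobut-2-en-1-one (fragment 1)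
Conditions: Pd(OAc)2 (cat.), SPhos (cat.), K3PO4, THF–H2O, 25 °C
Reagents that add atoms: none
Why: Suzuki–Miyaura coupling with an electron-rich biarylphosphine catalyst runs at room temperature, well below the temperature at which the cyclobutenone opens, and transfers the vinyl group with retention of the E geometry.

Step 12
Reactants: 19 methyl 2-(3,5-dihydroxyphenyl)acetate
Product: 21 2-[3,5-bis(benzyloxy)phenyl]acetic acid, via methyl ester 20 (not isolated)
Conditions: BnBr, K2CO3, DMF, 50 °C; then LiOH, H2O–MeOH, 25 °C; HCl (aq)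
Reagents that add atoms: benzyl bromide, BrCc1ccccc1; lithium hydroxide, [Li+].[OH-]
Why: Williamson benzylation of both phenols followed by saponification in the same pot gives the protected arylacetic acid.

Step 13
Reactants: 21 2-[3,5-bis(benzyloxy)phenyl]acetic acid; 22 (S)-4-benzyloxazolidin-2-one
Product: 24 (S)-4-benzyl-3-{2-[3,5-bis(benzyloxy)phenyl]acetyl}oxazolidin-2-one, via mixed pivalic anhydride 23 (not isolated)
Conditions: t-BuCOCl, Et3N, THF, −20 °C; then LiCl, 25 °C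
Reagents that add atoms: none
Why: N-acylation of the oxazolidinone through the mixed pivalic anhydride with lithium chloride activation is the standard way to attach the Evans auxiliary to an arylacetic acid.

Step 14
Reactants: 24 N-arylacetyl oxazolidinone; 25 2,4-bis(benzyloxy)benzaldehyde
Product: 27 (S)-4-benzyl-3-{(2S,3S)-2-[3,5-bis(benzyloxy)phenyl]-3-[2,4-bis(benzyloxy)phenyl]-3-hydroxypropanoyl}oxazolidin-2-one, via boron enolate 26 (not isolated)
Conditions: n-Bu2BOTf, i-Pr2NEt, CH2Cl2, −78 → 0 °C; 25, −78 → 0 °C; then pH 7 buffer, MeOH, H2O2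
Reagents that add atoms: none
Why: In the Evans syn-aldol reaction the (Z)-dibutylboron enolate reacts through a closed chair transition state in which the benzyl group of the auxiliary shields one enolate face, which sets the aryl-bearing carbon (the later C3′) and the carbinol carbon together as the 2S,3S syn pair.

Step 15
Reactants: 27 syn-aldol adduct
Product: 28 (S)-4-benzyl-3-{(2S,3S)-2-[3,5-bis(benzyloxy)phenyl]-3-[2,4-bis(benzyloxy)phenyl]-3-(tert-butyldimethylsilyloxy)propanoyl}oxazolidin-2-one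
Conditions: TBSOTf, 2,6-lutidine, CH2Cl2, −78 → 0 °C
Reagents that add atoms: tert-butyldimethylsilyl triflate, CC(C)(C)[Si](C)(C)OS(=O)(=O)C(F)(F)F
Why: O-silylation of the aldol hydroxyl blocks retro-aldol cleavage and protects the carbinol through the organolithium step.

Step 16
Reactants: 28 silylated aldol adduct
Product: 29 (2R,3S)-2-[3,5-bis(benzyloxy)phenyl]-3-[2,4-bis(benzyloxy)phenyl]-3-(tert-butyldimethylsilyloxy)propan-1-ol
Conditions: LiBH4, MeOH (1 equiv), THF, 0 °C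
Reagents that add atoms: none
Why: Reductive cleavage of the N-acyloxazolidinone with lithium borohydride gives the primary alcohol without touching the α-stereocentre and returns the auxiliary.

Step 17
Reactants: 29 primary alcohol
Product: 30 (2S,3S)-2-[3,5-bis(benzyloxy)phenyl]-3-[2,4-bis(benzyloxy)phenyl]-3-(tert-butyldimethylsilyloxy)propanal
Conditions: Dess–Martin periodinane, NaHCO3, CH2Cl2, 0 → 25 °C
Reagents that add atoms: none
Why: The buffered Dess–Martin oxidation is neutral, so the configurationally labile α-aryl aldehyde should form without epimerisation or loss of silanol, and it is used at once.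

Step 18
Reactants: 30 α-aryl aldehyde
Product: 31 (3S,4S)-1,1-dibromo-3-[3,5-bis(benzyloxy)phenyl]-4-[2,4-bis(benzyloxy)phenyl]-4-(tert-butyldimethylsilyloxy)but-1-ene
Conditions: CBr4, PPh3, 2,6-lutidine, CH2Cl2, 0 °C
Reagents that add atoms: carbon tetrabromide, BrC(Br)(Br)Br
Why: The Corey–Fuchs (Ramirez) dibromo-olefination is an essentially neutral Wittig-type reaction and therefore suits the enolisable aldehyde better than a base-mediated alkyne synthesis.

Step 19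
Reactants: 31 1,1-dibromoalkene
Product: 34 (3R,4S)-3-[3,5-bis(benzyloxy)phenyl]-4-[2,4-bis(benzyloxy)phenyl]-4-(tert-butyldimethylsilyloxy)-1-(triisopropylsilyloxy)but-1-yne (fragment 2), via lithium acetylide 32 (not isolated), via lithium ynolate 33 (not isolated)
Conditions: n-BuLi (2.1 equiv), THF, −78 °C; t-BuOOH/LiN(SiMe3)2, −78 → 0 °C; TIPSOTf, −78 → 25 °C
Reagents that add atoms: tert-butyl hydroperoxide, CC(C)(C)OO; triisopropylsilyl triflate, CC(C)[Si](C(C)C)(C(C)C)OS(=O)(=O)C(F)(F)F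
Why: Bromine–lithium exchange and Fritsch–Buttenberg–Wiechell rearrangement give the lithium acetylide, which lithium tert-butyl peroxide oxidises to the ynolate (Julia oxidation) and the bulky silyl triflate captures on oxygen, the two stereocentres taking no part.

Step 20
Reactants: 18 cyclobutenone (fragment 1); 34 siloxyalkyne (fragment 2)
Product: 39 2-{(1R,2S)-1-[3,5-bis(benzyloxy)phenyl]-2-[2,4-bis(benzyloxy)phenyl]-2-(tert-butyldimethylsilyloxy)ethyl}-5-{(2R,3R)-4-{[4-(benzyloxy)benzyl]oxy}-2-[4-(benzyloxy)phenyl]-6-[(E)-4-(benzyloxy)styryl]-2,3-dihydrobenzofuran-3-yl}-3-(triisopropylsilyloxy)phenol, via vinylketene 35 (not isolated), via 2-vinylcyclobutenone 36 (not isolated), via dienylketene 37 (not isolated), via cyclohexadienone 38 (not isolated)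
Conditions: 34 (1.2 equiv), PhMe (degassed), 80 → 110 °C
Reagents that add atoms: none
Why: On heating, 18 undergoes 4π electrocyclic opening to vinylketene 35, whose ketene C=C adds (2+2) to the electron-rich triple bond of 34 to give 2-vinylcyclobutenone 36; a second 4π opening gives dienylketene 37, 6π electrocyclisation gives cyclohexadienone 38, and tautomerisation gives phenol 39. This is the Danheiser benzannulation of a cyclobutenone with a siloxyalkyne, a known route to resorcinol mono-silyl ethers. The one new ring, the central benzene ring, is closed by the 6π electrocyclisation (former ketene carbon to former cyclobutenone CH2) after the (2+2) step has joined the two fragments through two C–C bonds. No stereocentre is created, and the four existing ones and the E-alkene should be untouched by the neutral thermal conditions. The only selectivity needed is regiochemical: the oxygen-polarised alkyne bonds through its carbon remote from oxygen to the electrophilic ketene carbonyl carbon, which places the chain of 34 between OH and OSi(i-Pr)3 and the substituent of 18 para to it.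

Step 21
Reactants: 39 mono-silyl resorcinol
Product: 41 (2R,3R)-2-[2,4-bis(benzyloxy)phenyl]-3-[3,5-bis(benzyloxy)phenyl]-6-{(2R,3R)-4-{[4-(benzyloxy)benzyl]oxy}-2-[4-(benzyloxy)phenyl]-6-[(E)-4-(benzyloxy)styryl]-2,3-dihydrobenzofuran-3-yl}-2,3-dihydrobenzofuran-4-ol, via triol 40 (not isolated)
Conditions: n-Bu4NF, AcOH, THF, 0 → 25 °C; then TsOH·H2O (cat.), CH2Cl2, 0 °C
Reagents that add atoms: none
Why: Fluoride removes both silyl groups, and catalytic acid then ionises the 2,4-dialkoxybenzylic alcohol to a stabilised cation that either of the two equivalent resorcinol oxygens captures in a 5-exo closure anti to the neighbouring aryl group, so the existing C3′ centre sets C2′ as R (2,3-trans, the kinetic and thermodynamic outcome).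

Step 22
Reactants: 41 benzyl-protected precursor
Product: 42 (2R,3R)-2-(2,4-dihydroxyphenyl)-3-(3,5-dihydroxyphenyl)-6-{(2R,3R)-4-hydroxy-2-(4-hydroxyphenyl)-6-[(E)-4-hydroxystyryl]-2,3-dihydrobenzofuran-3-yl}-2,3-dihydrobenzofuran-4-ol (CNP0118407.2)
Conditions: BCl3, C6HMe5, CH2Cl2, −78 °C; MeOH
Reagents that add atoms: none
Why: Boron trichloride with pentamethylbenzene as a non-basic benzyl-cation scavenger cleaves all aryl benzyl-type ethers at −78 °C, conditions under which the stilbene and the benzylic C–O bonds of both dihydrobenzofurans should survive, leaving the four stereocentres untouched.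

Compound list
1 | 4-bromo-2,6-dimethoxybenzaldehyde | COc1cc(Br)cc(OC)c1C=O | starting material
2 | 4-bromo-2,6-dihydroxybenzaldehyde | Oc1cc(Br)cc(O)c1C=O | intermediate
3 | 4-(benzyloxy)benzyl chloride | ClCc1ccc(OCc2ccccc2)cc1 | starting material
4 | 4-bromo-2,6-bis{[4-(benzyloxy)benzyl]oxy}benzaldehyde | O=Cc1c(OCc2ccc(OCc3ccccc3)cc2)cc(Br)cc1OCc1ccc(OCc2ccccc2)cc1 | intermediate
5 | 5-bromo-1,3-bis{[4-(benzyloxy)benzyl]oxy}-2-(2-methoxyvinyl)benzene (E/Z mixture) | COC=Cc1c(OCc2ccc(OCc3ccccc3)cc2)cc(Br)cc1OCc1ccc(OCc2ccccc2)cc1 | intermediate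
6 | methyl 2-(4-bromo-2,6-bis{[4-(benzyloxy)benzyl]oxy}phenyl)acetate | COC(=O)Cc1c(OCc2ccc(OCc3ccccc3)cc2)cc(Br)cc1OCc1ccc(OCc2ccccc2)cc1 | intermediate
7 | methyl 2-(4-bromo-2,6-bis{[4-(benzyloxy)benzyl]oxy}phenyl)-2-diazoacetate | COC(=O)C(=[N+]=[N-])c1c(OCc2ccc(OCc3ccccc3)cc2)cc(Br)cc1OCc1ccc(OCc2ccccc2)cc1 | intermediate
8 | methyl (2R,3S)-4-{[4-(benzyloxy)benzyl]oxy}-2-[4-(benzyloxy)phenyl]-6-bromo-2,3-dihydrobenzofuran-3-carboxylate (2,3-cis) | Brc1cc(OCc3ccc(OCc4ccccc4)cc3)c2c(c1)O[C@@H](c1ccc(OCc3ccccc3)cc1)[C@H]2C(=O)OC | intermediate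
9 | methyl (2R,3R)-4-{[4-(benzyloxy)benzyl]oxy}-2-[4-(benzyloxy)phenyl]-6-bromo-2,3-dihydrobenzofuran-3-carboxylate (2,3-trans) | Brc1cc(OCc3ccc(OCc4ccccc4)cc3)c2c(c1)O[C@@H](c1ccc(OCc3ccccc3)cc1)[C@@H]2C(=O)OC | intermediate
10 | (2R,3R)-4-{[4-(benzyloxy)benzyl]oxy}-2-[4-(benzyloxy)phenyl]-6-bromo-2,3-dihydrobenzofuran-3-carbaldehyde | Brc1cc(OCc3ccc(OCc4ccccc4)cc3)c2c(c1)O[C@@H](c1ccc(OCc3ccccc3)cc1)[C@@H]2C=O | intermediate
11 | (2R,3R)-4-{[4-(benzyloxy)benzyl]oxy}-2-[4-(benzyloxy)phenyl]-6-bromo-3-ethynyl-2,3-dihydrobenzofuran | Brc1cc(OCc3ccc(OCc4ccccc4)cc3)c2c(c1)O[C@@H](c1ccc(OCc3ccccc3)cc1)[C@@H]2C#C | intermediate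
12 | trichloroacetyl chloride | ClC(=O)C(Cl)(Cl)Cl | starting material
13 | dichloroketene | ClC(Cl)=C=O | intermediate
14 | 3-{(2R,3S)-4-{[4-(benzyloxy)benzyl]oxy}-2-[4-(benzyloxy)phenyl]-6-bromo-2,3-dihydrobenzofuran-3-yl}-4,4-dichlorocyclobut-2-en-1-one (2,3-trans) | Brc1cc(OCc3ccc(OCc4ccccc4)cc3)c2c(c1)O[C@@H](c1ccc(OCc3ccccc3)cc1)[C@@H]2C1=CC(=O)C1(Cl)Cl | intermediate
15 | 3-{(2R,3R)-4-{[4-(benzyloxy)benzyl]oxy}-2-[4-(benzyloxy)phenyl]-6-bromo-2,3-dihydrobenzofuran-3-yl}cyclobut-2-en-1-one | Brc1cc(OCc3ccc(OCc4ccccc4)cc3)c2c(c1)O[C@@H](c1ccc(OCc3ccccc3)cc1)[C@@H]2C1=CC(=O)C1 | intermediate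
16 | 1-(benzyloxy)-4-ethynylbenzene | C#Cc1ccc(OCc2ccccc2)cc1 | starting material
17 | (E)-2-{2-[4-(benzyloxy)phenyl]vinyl}-4,4,5,5-tetramethyl-1,3,2-dioxaborolane | CC1(C)OB(/C=C/c2ccc(OCc3ccccc3)cc2)OC1(C)C | intermediate
18 | 3-{(2R,3R)-4-{[4-(benzyloxy)benzyl]oxy}-2-[4-(benzyloxy)phenyl]-6-[(E)-4-(benzyloxy)styryl]-2,3-dihydrobenzofuran-3-yl}cyclobut-2-en-1-one (fragment 1) | C(c1ccccc1)Oc1ccc(/C=C/c2cc(OCc4ccc(OCc5ccccc5)cc4)c3c(c2)O[C@@H](c2ccc(OCc4ccccc4)cc2)[C@@H]3C2=CC(=O)C2)cc1 | intermediate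
19 | methyl 2-(3,5-dihydroxyphenyl)acetate | COC(=O)Cc1cc(O)cc(O)c1 | starting material
20 | methyl 2-[3,5-bis(benzyloxy)phenyl]acetate | COC(=O)Cc1cc(OCc2ccccc2)cc(OCc2ccccc2)c1 | intermediate
21 | 2-[3,5-bis(benzyloxy)phenyl]acetic acid | OC(=O)Cc1cc(OCc2ccccc2)cc(OCc2ccccc2)c1 | intermediate
22 | (S)-4-benzyloxazolidin-2-one | O=C1OC[C@H](Cc2ccccc2)N1 | starting material
23 | 2-[3,5-bis(benzyloxy)phenyl]acetic pivalic anhydride | CC(C)(C)C(=O)OC(=O)Cc1cc(OCc2ccccc2)cc(OCc2ccccc2)c1 | intermediate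
24 | (S)-4-benzyl-3-{2-[3,5-bis(benzyloxy)phenyl]acetyl}oxazolidin-2-one | O=C1OC[C@H](Cc2ccccc2)N1C(=O)Cc1cc(OCc2ccccc2)cc(OCc2ccccc2)c1 | intermediate
25 | 2,4-bis(benzyloxy)benzaldehyde | O=Cc1ccc(OCc2ccccc2)cc1OCc1ccccc1 | starting material
26 | (Z)-dibutylboron enolate of 24 [(S)-4-benzyl-3-{(Z)-2-[3,5-bis(benzyloxy)phenyl]-1-(dibutylboryloxy)vinyl}oxazolidin-2-one] | CCCCB(CCCC)O/C(=C\c1cc(OCc2ccccc2)cc(OCc2ccccc2)c1)N1[C@@H](Cc2ccccc2)COC1=O | intermediate
27 | (S)-4-benzyl-3-{(2S,3S)-2-[3,5-bis(benzyloxy)phenyl]-3-[2,4-bis(benzyloxy)phenyl]-3-hydroxypropanoyl}oxazolidin-2-one | O=C1OC[C@H](Cc2ccccc2)N1C(=O)[C@@H](c1cc(OCc2ccccc2)cc(OCc2ccccc2)c1)[C@H](O)c1ccc(OCc2ccccc2)cc1OCc1ccccc1 | intermediate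
28 | (S)-4-benzyl-3-{(2S,3S)-2-[3,5-bis(benzyloxy)phenyl]-3-[2,4-bis(benzyloxy)phenyl]-3-(tert-butyldimethylsilyloxy)propanoyl}oxazolidin-2-one | O=C1OC[C@H](Cc2ccccc2)N1C(=O)[C@@H](c1cc(OCc2ccccc2)cc(OCc2ccccc2)c1)[C@H](O[Si](C)(C)C(C)(C)C)c1ccc(OCc2ccccc2)cc1OCc1ccccc1 | intermediate
29 | (2R,3S)-2-[3,5-bis(benzyloxy)phenyl]-3-[2,4-bis(benzyloxy)phenyl]-3-(tert-butyldimethylsilyloxy)propan-1-ol | OC[C@@H](c1cc(OCc2ccccc2)cc(OCc2ccccc2)c1)[C@H](O[Si](C)(C)C(C)(C)C)c1ccc(OCc2ccccc2)cc1OCc1ccccc1 | intermediate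
30 | (2S,3S)-2-[3,5-bis(benzyloxy)phenyl]-3-[2,4-bis(benzyloxy)phenyl]-3-(tert-butyldimethylsilyloxy)propanal | O=C[C@@H](c1cc(OCc2ccccc2)cc(OCc2ccccc2)c1)[C@H](O[Si](C)(C)C(C)(C)C)c1ccc(OCc2ccccc2)cc1OCc1ccccc1 | intermediate
31 | (3S,4S)-1,1-dibromo-3-[3,5-bis(benzyloxy)phenyl]-4-[2,4-bis(benzyloxy)phenyl]-4-(tert-butyldimethylsilyloxy)but-1-ene | BrC(Br)=C[C@@H](c1cc(OCc2ccccc2)cc(OCc2ccccc2)c1)[C@H](O[Si](C)(C)C(C)(C)C)c1ccc(OCc2ccccc2)cc1OCc1ccccc1 | intermediate
32 | lithium acetylide: lithium (3R,4S)-3-[3,5-bis(benzyloxy)phenyl]-4-[2,4-bis(benzyloxy)phenyl]-4-(tert-butyldimethylsilyloxy)but-1-yn-1-ide | [Li]C#C[C@@H](c1cc(OCc2ccccc2)cc(OCc2ccccc2)c1)[C@H](O[Si](C)(C)C(C)(C)C)c1ccc(OCc2ccccc2)cc1OCc1ccccc1 | intermediate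
33 | lithium ynolate: lithium (3R,4S)-3-[3,5-bis(benzyloxy)phenyl]-4-[2,4-bis(benzyloxy)phenyl]-4-(tert-butyldimethylsilyloxy)but-1-yn-1-olate | [Li]OC#C[C@@H](c1cc(OCc2ccccc2)cc(OCc2ccccc2)c1)[C@H](O[Si](C)(C)C(C)(C)C)c1ccc(OCc2ccccc2)cc1OCc1ccccc1 | intermediate
34 | (3R,4S)-3-[3,5-bis(benzyloxy)phenyl]-4-[2,4-bis(benzyloxy)phenyl]-4-(tert-butyldimethylsilyloxy)-1-(triisopropylsilyloxy)but-1-yne (fragment 2) | CC(C)[Si](C(C)C)(C(C)C)OC#C[C@@H](c1cc(OCc2ccccc2)cc(OCc2ccccc2)c1)[C@H](O[Si](C)(C)C(C)(C)C)c1ccc(OCc2ccccc2)cc1OCc1ccccc1 | intermediate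
35 | vinylketene: 3-{(2R,3R)-4-{[4-(benzyloxy)benzyl]oxy}-2-[4-(benzyloxy)phenyl]-6-[(E)-4-(benzyloxy)styryl]-2,3-dihydrobenzofuran-3-yl}buta-1,3-dien-1-one | C(c1ccccc1)Oc1ccc(/C=C/c2cc(OCc4ccc(OCc5ccccc5)cc4)c3c(c2)O[C@@H](c2ccc(OCc4ccccc4)cc2)[C@@H]3C(=C)C=C=O)cc1 | intermediate
36 | 2-vinylcyclobutenone: 2-[(1R,2S)-chain of 34]-3-(triisopropylsilyloxy)-4-{1-[(2R,3R)-dihydrobenzofuran-3-yl unit of 18]vinyl}cyclobut-2-en-1-one (both C4 epimers) | C(c1ccccc1)Oc1ccc(/C=C/c2cc(OCc4ccc(OCc5ccccc5)cc4)c3c(c2)O[C@@H](c2ccc(OCc4ccccc4)cc2)[C@@H]3C(=C)C2C(=O)C([C@@H](c4cc(OCc5ccccc5)cc(OCc5ccccc5)c4)[C@H](O[Si](C)(C)C(C)(C)C)c4ccc(OCc5ccccc5)cc4OCc4ccccc4)=C2O[Si](C(C)C)(C(C)C)C(C)C)cc1 | intermediate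
37 | dienylketene: (3E)-2-[(1R,2S)-chain of 34]-5-[(2R,3R)-dihydrobenzofuran-3-yl unit of 18]-3-(triisopropylsilyloxy)hexa-1,3,5-trien-1-one | C(c1ccccc1)Oc1ccc(/C=C/c2cc(OCc4ccc(OCc5ccccc5)cc4)c3c(c2)O[C@@H](c2ccc(OCc4ccccc4)cc2)[C@@H]3C(=C)/C=C(O[Si](C(C)C)(C(C)C)C(C)C)\C([C@@H](c2cc(OCc4ccccc4)cc(OCc4ccccc4)c2)[C@H](O[Si](C)(C)C(C)(C)C)c2ccc(OCc4ccccc4)cc2OCc2ccccc2)=C=O)cc1 | intermediate
38 | cyclohexadienone: 2-[(1R,2S)-chain of 34]-5-[(2R,3R)-dihydrobenzofuran-3-yl unit of 18]-3-(triisopropylsilyloxy)cyclohexa-2,4-dien-1-one | C(c1ccccc1)Oc1ccc(/C=C/c2cc(OCc4ccc(OCc5ccccc5)cc4)c3c(c2)O[C@@H](c2ccc(OCc4ccccc4)cc2)[C@@H]3C2=CC(O[Si](C(C)C)(C(C)C)C(C)C)=C([C@@H](c4cc(OCc5ccccc5)cc(OCc5ccccc5)c4)[C@H](O[Si](C)(C)C(C)(C)C)c4ccc(OCc5ccccc5)cc4OCc4ccccc4)C(=O)C2)cc1 | intermediate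
39 | 2-{(1R,2S)-1-[3,5-bis(benzyloxy)phenyl]-2-[2,4-bis(benzyloxy)phenyl]-2-(tert-butyldimethylsilyloxy)ethyl}-5-{(2R,3R)-4-{[4-(benzyloxy)benzyl]oxy}-2-[4-(benzyloxy)phenyl]-6-[(E)-4-(benzyloxy)styryl]-2,3-dihydrobenzofuran-3-yl}-3-(triisopropylsilyloxy)phenol | C(c1ccccc1)Oc1ccc(/C=C/c2cc(OCc4ccc(OCc5ccccc5)cc4)c3c(c2)O[C@@H](c2ccc(OCc4ccccc4)cc2)[C@@H]3c2cc(O)c(c(O[Si](C(C)C)(C(C)C)C(C)C)c2)[C@@H](c2cc(OCc4ccccc4)cc(OCc4ccccc4)c2)[C@H](O[Si](C)(C)C(C)(C)C)c2ccc(OCc4ccccc4)cc2OCc2ccccc2)cc1 | intermediate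
40 | triol: 2-{(1R,2S)-1-[3,5-bis(benzyloxy)phenyl]-2-[2,4-bis(benzyloxy)phenyl]-2-hydroxyethyl}-5-{(2R,3R)-4-{[4-(benzyloxy)benzyl]oxy}-2-[4-(benzyloxy)phenyl]-6-[(E)-4-(benzyloxy)styryl]-2,3-dihydrobenzofuran-3-yl}benzene-1,3-diol | C(c1ccccc1)Oc1ccc(/C=C/c2cc(OCc4ccc(OCc5ccccc5)cc4)c3c(c2)O[C@@H](c2ccc(OCc4ccccc4)cc2)[C@@H]3c2cc(O)c(c(O)c2)[C@@H](c2cc(OCc4ccccc4)cc(OCc4ccccc4)c2)[C@H](O)c2ccc(OCc4ccccc4)cc2OCc2ccccc2)cc1 | intermediate
41 | (2R,3R)-2-[2,4-bis(benzyloxy)phenyl]-3-[3,5-bis(benzyloxy)phenyl]-6-{(2R,3R)-4-{[4-(benzyloxy)benzyl]oxy}-2-[4-(benzyloxy)phenyl]-6-[(E)-4-(benzyloxy)styryl]-2,3-dihydrobenzofuran-3-yl}-2,3-dihydrobenzofuran-4-ol | C(c1ccccc1)Oc1ccc(/C=C/c2cc(OCc4ccc(OCc5ccccc5)cc4)c3c(c2)O[C@@H](c2ccc(OCc4ccccc4)cc2)[C@@H]3c2cc(O)c3c(c2)O[C@@H](c2ccc(OCc4ccccc4)cc2OCc2ccccc2)[C@@H]3c2cc(OCc4ccccc4)cc(OCc4ccccc4)c2)cc1 | intermediate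
42 | (2R,3R)-2-(2,4-dihydroxyphenyl)-3-(3,5-dihydroxyphenyl)-6-{(2R,3R)-4-hydroxy-2-(4-hydroxyphenyl)-6-[(E)-4-hydroxystyryl]-2,3-dihydrobenzofuran-3-yl}-2,3-dihydrobenzofuran-4-ol (CNP0118407.2) | Oc1ccc(/C=C/c2cc(O)c3c(c2)O[C@@H](c2ccc(O)cc2)[C@@H]3c2cc(O)c3c(c2)O[C@@H](c2ccc(O)cc2O)[C@@H]3c2cc(O)cc(O)c2)cc1 | target

Total step count: 22. Longest linear sequence: 13 steps (steps 1–9, 11, 20, 21, 22); the siloxyalkyne branch (steps 12–19) and the boronate (step 10) are convergent.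

Steps most likely to fail

Step 20. The vinylketene released from 18 may be lost to dimerisation, to acylation of the phenol being formed, or to (2+2) addition across the stilbene before it meets the sterically shielded alkyne, and 18 is too valuable to be used in excess. Fallback: the ring is built one stage earlier. Bromide 15 (2 equiv) and 34 are heated in toluene (80 → 110 °C) to give the bromo-resorcinol mono-silyl ether F1; Suzuki coupling of F1 with 17 [Pd(OAc)2, SPhos, K3PO4, THF–H2O, 40 °C], now on a robust aryl bromide that has no strained ring, rejoins the route at 39.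

Step 11. The strained enone of 15 may be opened or oligomerised by phosphate or hydroxide, or palladium may insert into its acyl–carbon bond, while the transmetalation of the pinacol boronate is still slow. Fallback: a tin-based coupling without water or oxygen base. Radical hydrostannation of 16 (n-Bu3SnH, AIBN, PhMe, 80 °C) gives (E)-tributyl{2-[4-(benzyloxy)phenyl]vinyl}stannane F2, and Stille coupling of F2 with 15 [Pd(P(t-Bu)3)2, CsF, dioxane, 25 °C] returns to the route at 18.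

Step 4. Chromate may over-oxidise the electron-rich arene or cleave the enol ether double bond back to the aldehyde instead of stopping at the ester. Fallback: the oxidation is split into hydrolysis and a chlorite oxidation. Enol ether 5 is hydrolysed (HCl aq, THF, 25 °C) to 2-(4-bromo-2,6-bis{[4-(benzyloxy)benzyl]oxy}phenyl)acetaldehyde F3, Pinnick oxidation (NaClO2, NaH2PO4, 2-methyl-2-butene, t-BuOH–H2O) gives 2-(4-bromo-2,6-bis{[4-(benzyloxy)benzyl]oxy}phenyl)acetic acid F4, and O-methylation (MeI, K2CO3, DMF) returns to the route at 6.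

Further compounds
F1 | step 20 | bromo-resorcinol mono-silyl ether: 2-{(1R,2S)-1-[3,5-bis(benzyloxy)phenyl]-2-[2,4-bis(benzyloxy)phenyl]-2-(tert-butyldimethylsilyloxy)ethyl}-5-{(2R,3R)-4-{[4-(benzyloxy)benzyl]oxy}-2-[4-(benzyloxy)phenyl]-6-bromo-2,3-dihydrobenzofuran-3-yl}-3-(triisopropylsilyloxy)phenol | Brc1cc(OCc3ccc(OCc4ccccc4)cc3)c2c(c1)O[C@@H](c1ccc(OCc3ccccc3)cc1)[C@@H]2c1cc(O)c(c(O[Si](C(C)C)(C(C)C)C(C)C)c1)[C@@H](c1cc(OCc2ccccc2)cc(OCc2ccccc2)c1)[C@H](O[Si](C)(C)C(C)(C)C)c1ccc(OCc2ccccc2)cc1OCc1ccccc1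
F2 | step 11 | (E)-tributyl{2-[4-(benzyloxy)phenyl]vinyl}stannane | CCCC[Sn](CCCC)(CCCC)/C=C/c1ccc(OCc2ccccc2)cc1
F3 | step 4 | 2-(4-bromo-2,6-bis{[4-(benzyloxy)benzyl]oxy}phenyl)acetaldehyde | O=CCc1c(OCc2ccc(OCc3ccccc3)cc2)cc(Br)cc1OCc1ccc(OCc2ccccc2)cc1
F4 | step 4 | 2-(4-bromo-2,6-bis{[4-(benzyloxy)benzyl]oxy}phenyl)acetic acid | OC(=O)Cc1c(OCc2ccc(OCc3ccccc3)cc2)cc(Br)cc1OCc1ccc(OCc2ccccc2)cc1
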